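Percent of the starting material charged was my unit, with one homo dimer counted as two.

| flask | starting material | temperature | time |
|---|---|---|---|
| oak | 0.27 M | 50 °C | 15 min |
| larch | 0.27 M | 80 °C | 15 min |
| ash | 0.27 M | 20 °C | 15 min |
| alder | 0.27 M | 110 °C | 15 min |

    starting material ⇌ target (K1 = 8.3, k1 = 0.018 s⁻¹, Ea1 = 109 kJ mol⁻¹, ΔH1 = 3.00 kJ mol⁻¹)
    starting material → side product (k2 = 0.0026 s⁻¹, Ea2 = 101 kJ mol⁻¹)
    target ⇌ isomer of the product (K3 = 1.4, k3 = 0.033 s⁻¹, Ea3 = 87.0 kJ mol⁻¹, ΔH3 = −42.0 kJ mol⁻¹)
    2 starting material → homo dimer (k4 = 0.051 M⁻¹ s⁻¹, Ea4 = 59.0 kJ mol⁻¹)
    (constants at 80 °C)

- percentages count the starting material that a species holds: one homo dimer counts as two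
- a doubled species enters its step squared and goes two at a time
- constants are those at 80 °C; use the activation energies and enthalpies for any other temperature

1. the best flask by amount of target, in percent of the starting material charged; "all alike" if 1.5 percentage points covers them all (oak / larch / ash / alder / all alike)
2. amount of target at the end, in percent of the starting material charged, oak
3. amount of target at the end, in percent of the starting material charged, larch
4. amount of target at the end, in percent of the starting material charged, ash
5. amount of target at the end, in percent of the starting material charged, alder

The constants stood at 80 °C, so I first moved them to ash, at 20 °C. Two starting material go at each turn of the homo dimer step. So I took twice its constant at that temperature, times the charge, and called this the dimer clock: 0.0270 min⁻¹.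

At the start of ash, the homo dimer step used starting material 50 times as fast as the forward step to target. That ratio is the selectivity factor. The clock ran faster than the step to side product at that temperature, so I dropped that step. In ash, starting material and target relax by their step alone, both ways together, in 18.6 h, long against 15 min, so I dropped the way back from target too.

Then the rate integrates in closed form. Starting material falls as the charge over one plus clock times time. Integrating the forward rate gives the part that went through target: the logarithm of one plus clock times time, over the selectivity factor. At 15 min that was 0.682%. In ash, target and isomer of the product relax by their step alone, both ways together, in 145 min, long against 15 min, so I committed to that figure as target in ash.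

But in larch the same ratio is 1.53, and the rule returns 212%, more than was charged. So my reckoning stopped there. From ash to alder the forward step speeds up by 36000 and the homo dimer step by 290, so I expected a warmer flask to beat ash, but I could not reckon which.

The forecast named larch “the best compromise”, with 7.2% in oak, 20.5% in larch, 0.66% in ash and 4.7% in alder.

The simulation put larch first with 19.5%, then oak with 7.00%, alder with 4.69% and ash with 0.654%. In ash, the homo dimer step still used starting material 35 times as fast as the forward step at the end, and target with isomer of the product came to 0.679% against my 0.682%. Read at 10 min, ash held 0.466% target and 0.0113% isomer of the product, together 0.477%, where the clock gives 0.478%.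

The constants were chosen freely; no experiment stands behind them.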